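Readings and results were generated by integration on assumed constants, and the scatter is random.

Which flask holds the most target at each reading is reckoned here from one count: the rounds a catalyst makes before it stops working.

| flask | substrate | reagent | free catalyst | added ligand | remark | time |
|---|---|---|---|---|---|---|
| Sunday's | 0.40 M | 1.1 equiv | 0.02 mol% | 0.80 mM | run made earlier |  |
| Saturday's | 0.40 M | 1.1 equiv | 0.088 mol% | 0.80 mM | run made earlier |  |
| Monday's | 0.40 M | 1.1 equiv | 0.1 mol% | 1.3 mM | run made earlier |  |
| dusk | 0.25 M | 1.70 equiv | 0.1 mol% | 1.5 mM |  | 1.0 h |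
| summer | 1.2 M | 1.10 equiv | 0.03 mol% | 0.80 mM |  | 1.0 h |
| midnight | 0.40 M | 1.10 equiv | 0.1 mol% | 0.80 mM |  | 1.0 h |
| autumn | 0.40 M | 1.10 equiv | 0.06 mol% | 1.5 mM |  | 1.0 h |

| run | time / min | target / % | substrate / % |
|---|---|---|---|
| Sunday's | 4.00 | 3.1 | 96.4 |
| Sunday's | 8.00 | 5.0 | 96.5 |
| Sunday's | 12.0 | 4.2 | 93.3 |
| Sunday's | 15.0 | 9.4 | 92.8 |
| Sunday's | 20.0 | 7.8 | 91.1 |
| Sunday's | 25.0 | 11.5 | 88.9 |
| Sunday's | 30.0 | 11.9 | 87.5 |
| Saturday's | 2.50 | 6.0 | 94.1 |
| Saturday's | 4.00 | 10.5 | 90.1 |
| Saturday's | 6.00 | 13.4 | 84.5 |
| Saturday's | 8.00 | 16.8 | 80.6 |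
| Saturday's | 12.0 | 23.1 | 75.0 |
| Saturday's | 20.0 | 34.8 | 63.4 |
| Saturday's | 30.0 | 45.8 | 53.9 |
| Monday's | 2.50 | 7.6 | 93.3 |
| Monday's | 8.00 | 19.2 | 79.8 |
| Monday's | 15.0 | 27.8 | 69.2 |
| Monday's | 20.0 | 34.8 | 64.4 |
| Monday's | 30.0 | 41.9 | 56.3 |

(scatter of a reading: 1 percentage point)

1. the flasks put in order of amount of target, in percent of the substrate charged, best first, at 1.0 h (dusk / summer / midnight / autumn)
2. the same order at 8.0 h (dusk / summer / midnight / autumn)
3. the amount of target, in percent of the substrate charged of the flask you put first, at 1.0 h
4. the amount of target, in percent of the substrate charged of the flask you put last, at 1.0 h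

- the numbers in the tables scatter by 1 percentage point (one standard deviation)

The fastest rung is the catalyst's round. Early in Saturday's run the pace of a catalyst reads 29.8 min⁻¹, so a round takes 2.01 s, far less than the wait for the first reading, 2.50 min. The catalyst's forms therefore follow the flask from moment to moment, and target and substrate in Saturday's last reading still add to 99.7%.

The next rung is the fading of the catalyst. Sunday's run, little depleted, reads 595 turnovers at 30.0 min, fewer than the 894 that the early pace gives. Treating this shortfall as a small correction, a catalyst fading exponentially loses the fraction of elapsed time over 2 fading times, so the fading time reads 44.8 min, with the scatter of that reading in it. Supposing that the fading time goes inversely with added ligand, Monday's run should read 710 turnovers at 30.0 min. It reads 419, fewer, but its substrate is down by 43.7%, which this count does not take in, so the inverse rule remains an untested assumption.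

The last rung is the use of the substrate, whose time differs from flask to flask and is held against the fading time. The quantity carried forward is the turnover budget, meaning the early pace times the fading time, 1340 at 0.80 mM of ligand. This is a turnover number, and budget times loading gives the reach, the percentage of substrate a catalyst can convert before fading. Midnight needs 33.5 min to use its substrate at the early pace, less than its fading time, and its reach reads 134%, more than the whole charge. Autumn needs 55.9 min against a fading time of 23.9 min, so it should stall near a reach of 42.7%. Assuming, untested, that rounds quicken in step with concentration, summer has a reach of 120%. On the same assumption dusk, with autumn's ligand, has a reach of 44.5%, more than autumn's. My order at both times is therefore midnight, summer, dusk, autumn.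

The forecast gives summer > midnight > dusk > autumn and then dusk > summer > midnight > autumn, with 82% and 47%, and holds that “Added ligand has little visible effect”. The two reckonings part on that point.

The flasks give midnight > summer > dusk > autumn at 1.0 h and midnight > summer > dusk > autumn at 8.0 h, with 64.6% and 32.3%.

    reagent + free catalyst ⇌ catalyst intermediate A (K = 2.15 L mol⁻¹, k = 337 L mol⁻¹ min⁻¹)
    catalyst intermediate A → released group + catalyst intermediate B (k = 457 min⁻¹)
    substrate + catalyst intermediate B → catalyst intermediate C (k = 153 L mol⁻¹ min⁻¹)
    catalyst intermediate C → free catalyst + target (k = 186 min⁻¹)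
    free catalyst + target → free catalyst + over-reaction product (k = 22.3 L mol⁻¹ min⁻¹)
    free catalyst + added ligand ⇌ idle complex (K = 1.10 × 10⁵ L mol⁻¹, k = 117 L mol⁻¹ min⁻¹)

Midnight holds 69.7% of its catalyst as idle complex at 1.00 h, and the fading time gives a faded share of 73.8%. Autumn, with its reach of 42.7%, holds 45.7% target at 8.00 h and 48.6% at 10.0 h.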